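**Retrosynthetic overview**
- Last operations: one global fluoride desilylation, preceded by formation of the C3–CH2 bond through trans-selective alkylation of a (4R)-4-benzyl-γ-butyrolactone enolate with a silylated benzylic bromide that already carries the threo-(7''R,8''R) arylglycerol 8-O-4 ether.
- The lactone is the only ring made. It comes from a catalytic asymmetric Baeyer–Villiger ring expansion of a prochiral 3-benzylcyclobutanone (1,2-shift of one enantiotopic CH2 from carbon to oxygen); this is the key step. The cyclobutanone comes from a Ni cross-electrophile coupling.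
- Arylglycerol ether: aryl iodide + CO + ethyl diazoacetate (C7''–C8''–C9''), Rh O–H insertion of the ring 2 phenol (C8''–O bond), then Ru transfer hydrogenation with dynamic kinetic resolution to set C7'' and C8''.
- All three guaiacyl rings come from catechol through one common 4-iodo-2-methoxyphenol.

Definitions: ring 1 = aryl of the C4 benzyl group, ring 2 = aryl of the C3 benzyl group (bears the ether), ring 3 = aryl of the glycerol unit; C7''–C9'' = glycerol carbons; TIPS = triisopropylsilyl; TBS = tert-butyldimethylsilyl.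

Assumption: 5 is bought as the dimethyl ketal of 3-(bromomethyl)cyclobutan-1-one; the ketal is only a protecting group and is removed in the work-up of step 4.

Assumption: the sense of induction in steps 5 and 8 is assigned by analogy with related substrates; if the opposite sense is found, the antipodal ligand is used.

**Route**

Step 1
Reactants: 1 catechol
Product: 2 guaiacol (2-methoxyphenol)
Conditions: MeI (0.9 equiv), K2CO3, acetone, reflux
Reagents that add atoms: iodomethane, CI
Why: Williamson ether synthesis on the monophenoxide, with the diol in excess so that dimethylation stays low and 2 is separated from 1 and from veratrole by acid–base extraction.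

Step 2
Reactants: 2 guaiacol
Product: 3 4-iodo-2-methoxyphenol
Conditions: NIS, TsOH·H2O (10 mol %), MeCN, 0 °C to rt
Reagents that add atoms: N-iodosuccinimide, O=C1CCC(=O)N1I
Why: electrophilic aromatic iodination goes para to the free OH, which is a stronger donor than OMe, giving the 1,3,4-pattern needed for all three rings.

Step 3
Reactants: 3 4-iodo-2-methoxyphenol
Product: 4 (4-iodo-2-methoxyphenoxy)triisopropylsilane
Conditions: TIPSCl, imidazole, DMF, rt
Reagents that add atoms: chlorotriisopropylsilane, CC(C)[Si](Cl)(C(C)C)C(C)C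
Why: imidazole-promoted O-silylation gives an aryl silyl ether that survives organometallic, peracid and hydride steps and leaves with the other silyl groups in step 14.

Step 4
Reactants: 4 (4-iodo-2-methoxyphenoxy)triisopropylsilane; 5 3-(bromomethyl)-1,1-dimethoxycyclobutane
Product: 7 3-[(3-methoxy-4-triisopropylsilyloxyphenyl)methyl]cyclobutan-1-one, via dimethyl ketal 6 (not isolated)
Conditions: NiI2 (10 mol %), 4,4'-di-tert-butyl-2,2'-bipyridine (10 mol %), pyridine (10 mol %), NaI (25 mol %), Zn dust (2 equiv), DMPU, 60 °C; then 1 M HCl, THF, rt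
Reagents that add atoms: water, O
Why: Ni-catalysed reductive cross-electrophile coupling of an aryl iodide with a primary alkyl bromide forms the aryl–CH2 bond, the ketal keeps the cyclobutylmethyl radical from fragmenting towards an acyl-stabilised radical, and the acidic work-up hydrolyses the ketal.

Step 5
Reactants: 7 3-[(3-methoxy-4-triisopropylsilyloxyphenyl)methyl]cyclobutan-1-one
Product: 8 (4R)-4-[(3-methoxy-4-triisopropylsilyloxyphenyl)methyl]oxolan-2-one
Conditions: Sc(OTf)3 (5 mol %), chiral C2-symmetric N,N'-dioxide bis(2,6-diisopropylanilide) ligand of the pipecolic acid type (6 mol %, antipode that gives the R lactone), m-CPBA (1.2 equiv), EtOAc, −20 °C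
Reagents that add atoms: 3-chloroperoxybenzoic acid, OOC(=O)c1cccc(Cl)c1
Why: catalytic asymmetric Baeyer–Villiger oxidation, in which the peracid adds to the Sc-bound ketone and one of the two enantiotopic CH2 groups of the chiral Criegee adduct migrates from carbon to oxygen, expanding the four-membered ketone to the lactone and setting C4 as R (85–95% ee expected, the rest removed as a diastereomer after step 13).

Step 6
Reactants: 4 (4-iodo-2-methoxyphenoxy)triisopropylsilane; 9 ethyl diazoacetate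
Product: 10 ethyl 2-diazo-3-(3-methoxy-4-triisopropylsilyloxyphenyl)-3-oxopropanoate
Conditions: Pd(PPh3)4 (5 mol %), CO (1 atm), Et3N, Bu4NBr, MeCN, 45 °C
Reagents that add atoms: carbon monoxide, [C-]#[O+]
Why: Pd-catalysed carbonylative coupling, in which zerovalent palladium inserts into the Ar–I bond, CO insertion gives an aroyl–Pd species and this acylates the diazo carbon with the diazo group retained, assembling C7''–C8''–C9'' in one operation.

Step 7
Reactants: 10 ethyl 2-diazo-3-(3-methoxy-4-triisopropylsilyloxyphenyl)-3-oxopropanoate; 3 4-iodo-2-methoxyphenol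
Product: 11 ethyl 2-(4-iodo-2-methoxyphenoxy)-3-(3-methoxy-4-triisopropylsilyloxyphenyl)-3-oxopropanoate (racemic)
Conditions: Rh2(OAc)4 (1 mol %), 3 (1.2 equiv), toluene, 80 °C, slow addition of 10
Reagents that add atoms: none
Why: Rh-carbenoid O–H insertion into the phenol (oxonium ylide, then proton shift) forms the C8''–O–aryl bond, and the racemic outcome does not matter because this centre is configurationally labile.

Step 8
Reactants: 11 ethyl 2-(4-iodo-2-methoxyphenoxy)-3-(3-methoxy-4-triisopropylsilyloxyphenyl)-3-oxopropanoate (racemic)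
Product: 12 ethyl (2S,3R)-3-hydroxy-2-(4-iodo-2-methoxyphenoxy)-3-(3-methoxy-4-triisopropylsilyloxyphenyl)propanoate
Conditions: RuCl[(S,S)-TsDPEN](p-cymene) (2 mol %), HCO2H/Et3N (5:2), CH2Cl2, 30 °C
Reagents that add atoms: none
Why: Proposed new method: Noyori–Ikariya asymmetric transfer hydrogenation with dynamic kinetic resolution applied to an α-aryloxy β-aryl β-keto ester of the lignin type, a substrate class on which it has not been shown; the α-H of 11 (flanked by ketone, ester and aryloxy group) epimerises quickly through the enol in HCO2H/Et3N while the (S,S)-Ru hydride reduces only the matched epimer by outer-sphere hydride transfer to the aryl-ketone face fixed by the arene CH/π contact (giving 3R) with the aryloxy group anti to the incoming hydride (polar Felkin–Anh, giving the syn or threo 2S,3R alcohol), the closest known reaction type being the syn-selective transfer hydrogenation with dynamic kinetic resolution of α-alkoxy β-keto esters.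

Step 9
Reactants: 12 ethyl (2S,3R)-3-hydroxy-2-(4-iodo-2-methoxyphenoxy)-3-(3-methoxy-4-triisopropylsilyloxyphenyl)propanoate
Product: 13 (1R,2R)-2-(4-iodo-2-methoxyphenoxy)-1-(3-methoxy-4-triisopropylsilyloxyphenyl)propane-1,3-diol
Conditions: LiBH4, THF, 0 °C to rt
Reagents that add atoms: none
Why: borohydride reduction of an ester activated by its α-oxygen and chelating β-hydroxyl gives the primary alcohol without touching the aryl iodide, the silyl ether or either stereocentre (the 2S label becomes 2R only through the priority change).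

Step 10
Reactants: 13 (1R,2R)-2-(4-iodo-2-methoxyphenoxy)-1-(3-methoxy-4-triisopropylsilyloxyphenyl)propane-1,3-diol
Product: 14 (1R,2R)-1,3-bis(tert-butyldimethylsilyloxy)-2-(4-iodo-2-methoxyphenoxy)-1-(3-methoxy-4-triisopropylsilyloxyphenyl)propane
Conditions: TBSOTf (2.4 equiv), 2,6-lutidine, CH2Cl2, −78 to 0 °C
Reagents that add atoms: tert-butyldimethylsilyl trifluoromethanesulfonate, CC(C)(C)[Si](C)(C)OS(=O)(=O)C(F)(F)F
Why: silyl triflate etherification caps the primary and the hindered benzylic hydroxyl so that the organolithium, Appel and enolate steps are possible and one fluoride treatment frees everything at the end.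

Step 11
Reactants: 14 (1R,2R)-1,3-bis(tert-butyldimethylsilyloxy)-2-(4-iodo-2-methoxyphenoxy)-1-(3-methoxy-4-triisopropylsilyloxyphenyl)propane
Product: 17 [4-[(1R,2R)-1,3-bis(tert-butyldimethylsilyloxy)-1-(3-methoxy-4-triisopropylsilyloxyphenyl)propan-2-yl]oxy-3-methoxyphenyl]methanol, via aryllithium 15 (not isolated), via aldehyde 16 (not isolated)
Conditions: n-BuLi (1.05 equiv), THF, −78 °C; DMF, −78 to 0 °C; then MeOH, NaBH4, 0 °C
Reagents that add atoms: N,N-dimethylformamide, CN(C)C=O
Why: iodine–lithium exchange is faster at −78 °C than any attack on the silyl ethers, Bouveault formylation with DMF installs the benzylic carbon and borohydride reduces the aldehyde in the same flask.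

Step 12
Reactants: 17 [4-[(1R,2R)-1,3-bis(tert-butyldimethylsilyloxy)-1-(3-methoxy-4-triisopropylsilyloxyphenyl)propan-2-yl]oxy-3-methoxyphenyl]methanol
Product: 18 4-(bromomethyl)-1-[(1R,2R)-1,3-bis(tert-butyldimethylsilyloxy)-1-(3-methoxy-4-triisopropylsilyloxyphenyl)propan-2-yl]oxy-2-methoxybenzene
Conditions: CBr4, PPh3, 2,6-lutidine, CH2Cl2, 0 °C; used at once
Reagents that add atoms: tetrabromomethane, BrC(Br)(Br)Br
Why: the Appel reaction converts the primary benzylic alcohol into the bromide under neutral conditions that leave the silyl ethers and the benzylic C7'' ether untouched.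

Step 13
Reactants: 8 (4R)-4-[(3-methoxy-4-triisopropylsilyloxyphenyl)methyl]oxolan-2-one; 18 4-(bromomethyl)-1-[(1R,2R)-1,3-bis(tert-butyldimethylsilyloxy)-1-(3-methoxy-4-triisopropylsilyloxyphenyl)propan-2-yl]oxy-2-methoxybenzene
Product: 20 (3R,4R)-3-[[4-[(1R,2R)-1,3-bis(tert-butyldimethylsilyloxy)-1-(3-methoxy-4-triisopropylsilyloxyphenyl)propan-2-yl]oxy-3-methoxyphenyl]methyl]-4-[(3-methoxy-4-triisopropylsilyloxyphenyl)methyl]oxolan-2-one, via lithium enolate 19 (not isolated)
Conditions: LiN(SiMe3)2 (1.1 equiv), THF, −78 °C; then 18, DMPU, −78 to −30 °C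
Reagents that add atoms: none
Why: enolate alkylation of the γ-butyrolactone takes the benzylic bromide on the face anti to the C4 substituent and so sets C3 as R (trans), the standard 1,2-induction of dibenzylbutyrolactone lignan syntheses, and the minor diastereomer arising from residual ent-8 is removed by chromatography.

Step 14
Reactants: 20 (3R,4R)-3-[[4-[(1R,2R)-1,3-bis(tert-butyldimethylsilyloxy)-1-(3-methoxy-4-triisopropylsilyloxyphenyl)propan-2-yl]oxy-3-methoxyphenyl]methyl]-4-[(3-methoxy-4-triisopropylsilyloxyphenyl)methyl]oxolan-2-one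
Product: 21 (3R,4R)-3-[[4-[(1R,2R)-1,3-dihydroxy-1-(4-hydroxy-3-methoxyphenyl)propan-2-yl]oxy-3-methoxyphenyl]methyl]-4-[(4-hydroxy-3-methoxyphenyl)methyl]oxolan-2-one (CNP0305334.1)
Conditions: Bu4NF (6 equiv), AcOH (6 equiv), THF, 0 °C to rt
Reagents that add atoms: none
Why: buffered fluoride desilylation removes the two aryl TIPS and two TBS groups in one operation without base-induced lactone epimerisation or opening and without acid that could ionise the benzylic C7'' centre.

**Compound list**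

1 | catechol (benzene-1,2-diol) | Oc1ccccc1O | starting material
2 | guaiacol (2-methoxyphenol) | COc1ccccc1O | intermediate
3 | 4-iodo-2-methoxyphenol | COc1cc(I)ccc1O | intermediate
4 | (4-iodo-2-methoxyphenoxy)triisopropylsilane | COc1cc(I)ccc1O[Si](C(C)C)(C(C)C)C(C)C | intermediate
5 | 3-(bromomethyl)-1,1-dimethoxycyclobutane | COC1(OC)CC(CBr)C1 | starting material
6 | [4-[(3,3-dimethoxycyclobutyl)methyl]-2-methoxyphenoxy]triisopropylsilane | COc1cc(CC2CC(OC)(OC)C2)ccc1O[Si](C(C)C)(C(C)C)C(C)C | intermediate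
7 | 3-[(3-methoxy-4-triisopropylsilyloxyphenyl)methyl]cyclobutan-1-one | COc1cc(CC2CC(=O)C2)ccc1O[Si](C(C)C)(C(C)C)C(C)C | intermediate
8 | (4R)-4-[(3-methoxy-4-triisopropylsilyloxyphenyl)methyl]oxolan-2-one | COc1cc(C[C@H]2COC(=O)C2)ccc1O[Si](C(C)C)(C(C)C)C(C)C | intermediate
9 | ethyl diazoacetate | CCOC(=O)C=[N+]=[N-] | starting material
10 | ethyl 2-diazo-3-(3-methoxy-4-triisopropylsilyloxyphenyl)-3-oxopropanoate | CCOC(=O)C(=[N+]=[N-])C(=O)c1ccc(O[Si](C(C)C)(C(C)C)C(C)C)c(OC)c1 | intermediate
11 | ethyl 2-(4-iodo-2-methoxyphenoxy)-3-(3-methoxy-4-triisopropylsilyloxyphenyl)-3-oxopropanoate (racemic) | CCOC(=O)C(Oc1ccc(I)cc1OC)C(=O)c1ccc(O[Si](C(C)C)(C(C)C)C(C)C)c(OC)c1 | intermediate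
12 | ethyl (2S,3R)-3-hydroxy-2-(4-iodo-2-methoxyphenoxy)-3-(3-methoxy-4-triisopropylsilyloxyphenyl)propanoate | CCOC(=O)[C@@H](Oc1ccc(I)cc1OC)[C@H](O)c1ccc(O[Si](C(C)C)(C(C)C)C(C)C)c(OC)c1 | intermediate
13 | (1R,2R)-2-(4-iodo-2-methoxyphenoxy)-1-(3-methoxy-4-triisopropylsilyloxyphenyl)propane-1,3-diol | COc1cc(I)ccc1O[C@H](CO)[C@H](O)c1ccc(O[Si](C(C)C)(C(C)C)C(C)C)c(OC)c1 | intermediate
14 | (1R,2R)-1,3-bis(tert-butyldimethylsilyloxy)-2-(4-iodo-2-methoxyphenoxy)-1-(3-methoxy-4-triisopropylsilyloxyphenyl)propane | COc1cc(I)ccc1O[C@H](CO[Si](C)(C)C(C)(C)C)[C@H](O[Si](C)(C)C(C)(C)C)c1ccc(O[Si](C(C)C)(C(C)C)C(C)C)c(OC)c1 | intermediate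
15 | [4-[(1R,2R)-1,3-bis(tert-butyldimethylsilyloxy)-1-(3-methoxy-4-triisopropylsilyloxyphenyl)propan-2-yl]oxy-3-methoxyphenyl]lithium | COc1cc([Li])ccc1O[C@H](CO[Si](C)(C)C(C)(C)C)[C@H](O[Si](C)(C)C(C)(C)C)c1ccc(O[Si](C(C)C)(C(C)C)C(C)C)c(OC)c1 | intermediate
16 | 4-[(1R,2R)-1,3-bis(tert-butyldimethylsilyloxy)-1-(3-methoxy-4-triisopropylsilyloxyphenyl)propan-2-yl]oxy-3-methoxybenzaldehyde | COc1cc(C=O)ccc1O[C@H](CO[Si](C)(C)C(C)(C)C)[C@H](O[Si](C)(C)C(C)(C)C)c1ccc(O[Si](C(C)C)(C(C)C)C(C)C)c(OC)c1 | intermediate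
17 | [4-[(1R,2R)-1,3-bis(tert-butyldimethylsilyloxy)-1-(3-methoxy-4-triisopropylsilyloxyphenyl)propan-2-yl]oxy-3-methoxyphenyl]methanol | COc1cc(CO)ccc1O[C@H](CO[Si](C)(C)C(C)(C)C)[C@H](O[Si](C)(C)C(C)(C)C)c1ccc(O[Si](C(C)C)(C(C)C)C(C)C)c(OC)c1 | intermediate
18 | 4-(bromomethyl)-1-[(1R,2R)-1,3-bis(tert-butyldimethylsilyloxy)-1-(3-methoxy-4-triisopropylsilyloxyphenyl)propan-2-yl]oxy-2-methoxybenzene | COc1cc(CBr)ccc1O[C@H](CO[Si](C)(C)C(C)(C)C)[C@H](O[Si](C)(C)C(C)(C)C)c1ccc(O[Si](C(C)C)(C(C)C)C(C)C)c(OC)c1 | intermediate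
19 | lithium enolate of 8, lithium (3R)-3-[(3-methoxy-4-triisopropylsilyloxyphenyl)methyl]-2,3-dihydrofuran-5-olate | [Li]OC1=C[C@@H](Cc2ccc(O[Si](C(C)C)(C(C)C)C(C)C)c(OC)c2)CO1 | intermediate
20 | (3R,4R)-3-[[4-[(1R,2R)-1,3-bis(tert-butyldimethylsilyloxy)-1-(3-methoxy-4-triisopropylsilyloxyphenyl)propan-2-yl]oxy-3-methoxyphenyl]methyl]-4-[(3-methoxy-4-triisopropylsilyloxyphenyl)methyl]oxolan-2-one | COc1cc(C[C@H]2COC(=O)[C@@H]2Cc2ccc(O[C@H](CO[Si](C)(C)C(C)(C)C)[C@H](O[Si](C)(C)C(C)(C)C)c3ccc(O[Si](C(C)C)(C(C)C)C(C)C)c(OC)c3)c(OC)c2)ccc1O[Si](C(C)C)(C(C)C)C(C)C | intermediate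
21 | (3R,4R)-3-[[4-[(1R,2R)-1,3-dihydroxy-1-(4-hydroxy-3-methoxyphenyl)propan-2-yl]oxy-3-methoxyphenyl]methyl]-4-[(4-hydroxy-3-methoxyphenyl)methyl]oxolan-2-one | COc1cc(C[C@H]2COC(=O)[C@@H]2Cc2ccc(O[C@H](CO)[C@H](O)c3ccc(O)c(OC)c3)c(OC)c2)ccc1O | target

**Step count**

Total steps: 14. Longest linear sequence: 12 steps (1, 2, 3, 6, 7, 8, 9, 10, 11, 12, 13, 14).

**Steps most likely to fail and their fallbacks**

Step 5 (enantioselectivity of the Baeyer–Villiger ring expansion with a flexible benzyl substituent). The fallback sets out from 7 and comes back at 8. It replaces oxidative desymmetrisation by enantiotopic deprotonation and ring cleavage: 7 is treated with a chiral lithium bis(1-phenylethyl)amide and Me3SiCl (THF, −100 °C, internal quench) to give the silyl enol ether (R)-trimethyl-[3-[(3-methoxy-4-triisopropylsilyloxyphenyl)methyl]cyclobut-1-en-1-yl]oxysilane F1. Ozonolysis (O3, CH2Cl2/MeOH, −78 °C) cleaves the enol double bond to the aldehyde acid (3R)-3-formyl-4-(3-methoxy-4-triisopropylsilyloxyphenyl)butanoic acid F2. NaBH4 added to the same flask gives the hydroxy acid (3R)-4-hydroxy-3-[(3-methoxy-4-triisopropylsilyloxyphenyl)methyl]butanoic acid F3, which closes to 8 on acidification with 1 M HCl.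

Step 6 (carbonylative coupling with a diazo partner, which is sensitive to Pd-induced diazo decomposition). The fallback sets out from 4 and 3 and comes back at 11, so step 7 is bypassed as well. It is a crossed Claisen route:
- 4 is lithiated (n-BuLi, THF, −78 °C) and carboxylated with CO2 to 3-methoxy-4-triisopropylsilyloxybenzoic acid F4.
- 3 is alkylated with ethyl bromoacetate (K2CO3, acetone) to ethyl 2-(4-iodo-2-methoxyphenoxy)acetate F5.
- F4 is activated with 1,1'-carbonyldiimidazole to the acyl imidazole (imidazol-1-yl)(3-methoxy-4-triisopropylsilyloxyphenyl)methanone F6.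
- F5 is converted with LiN(SiMe3)2 (2.2 equiv, THF, −78 °C) into its lithium enolate F7, which is C-acylated by F6 to give 11.

Step 8 (the proposed transfer hydrogenation with dynamic kinetic resolution; the aryloxy group may lower syn selectivity or rate). The fallback uses known auxiliary-controlled aldol chemistry, sets out from 3 and 4 and comes back at 13, so steps 6, 7 and 9 are not run:
- 3 is alkylated with commercial (S)-4-benzyl-3-(chloroacetyl)oxazolidin-2-one (K2CO3, NaI, acetone) to (S)-4-benzyl-3-[2-(4-iodo-2-methoxyphenoxy)acetyl]oxazolidin-2-one F8.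
- 4 is converted (n-BuLi, THF, −78 °C; DMF) into 3-methoxy-4-triisopropylsilyloxybenzaldehyde F9.
- F8 is enolised with Bu2BOTf and i-Pr2NEt (CH2Cl2, −78 °C) to the Z dibutylboron enolate F10, which adds to F9 to give the Evans syn aldol adduct (S)-4-benzyl-3-[(2S,3R)-3-hydroxy-2-(4-iodo-2-methoxyphenoxy)-3-(3-methoxy-4-triisopropylsilyloxyphenyl)propanoyl]oxazolidin-2-one F11.
- NaBH4 in THF/H2O cleaves the auxiliary reductively and gives 13.

**Further compounds**

F1 | step 5 | (R)-trimethyl-[3-[(3-methoxy-4-triisopropylsilyloxyphenyl)methyl]cyclobut-1-en-1-yl]oxysilane | C[Si](C)(C)OC1=C[C@H](Cc2ccc(O[Si](C(C)C)(C(C)C)C(C)C)c(OC)c2)C1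
F2 | step 5 | (3R)-3-formyl-4-(3-methoxy-4-triisopropylsilyloxyphenyl)butanoic acid | OC(=O)C[C@H](C=O)Cc1ccc(O[Si](C(C)C)(C(C)C)C(C)C)c(OC)c1
F3 | step 5 | (3R)-4-hydroxy-3-[(3-methoxy-4-triisopropylsilyloxyphenyl)methyl]butanoic acid | OC(=O)C[C@H](CO)Cc1ccc(O[Si](C(C)C)(C(C)C)C(C)C)c(OC)c1
F4 | step 6 | 3-methoxy-4-triisopropylsilyloxybenzoic acid | COc1cc(C(O)=O)ccc1O[Si](C(C)C)(C(C)C)C(C)C
F5 | step 6 | ethyl 2-(4-iodo-2-methoxyphenoxy)acetate | CCOC(=O)COc1ccc(I)cc1OC
F6 | step 6 | (imidazol-1-yl)(3-methoxy-4-triisopropylsilyloxyphenyl)methanone | COc1cc(C(=O)n2ccnc2)ccc1O[Si](C(C)C)(C(C)C)C(C)C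
F7 | step 6 | lithium enolate of F5 | CCOC(O[Li])=COc1ccc(I)cc1OC
F8 | step 8 | (S)-4-benzyl-3-[2-(4-iodo-2-methoxyphenoxy)acetyl]oxazolidin-2-one | COc1cc(I)ccc1OCC(=O)N1[C@@H](Cc2ccccc2)COC1=O
F9 | step 8 | 3-methoxy-4-triisopropylsilyloxybenzaldehyde | COc1cc(C=O)ccc1O[Si](C(C)C)(C(C)C)C(C)C
F10 | step 8 | Z dibutylboron enolate of F8 | CCCCB(CCCC)O/C(=C\Oc1ccc(I)cc1OC)N1[C@@H](Cc2ccccc2)COC1=O
F11 | step 8 | (S)-4-benzyl-3-[(2S,3R)-3-hydroxy-2-(4-iodo-2-methoxyphenoxy)-3-(3-methoxy-4-triisopropylsilyloxyphenyl)propanoyl]oxazolidin-2-one | COc1cc(I)ccc1O[C@H](C(=O)N1[C@@H](Cc2ccccc2)COC1=O)[C@H](O)c1ccc(O[Si](C(C)C)(C(C)C)C(C)C)c(OC)c1
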